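**Numbering used throughout:** 1 2,5-dimethoxybenzyl chloride; 2 its triphenylphosphonium chloride; 3 isovanillin; 4 the phosphonium ylide; 5 the C–D stilbene phenol; 6 the C–D bibenzyl phenol; 7 4-bromophenylboronic acid; 8 the ring B aryl bromide carrying rings C and D; 9 3-bromoanisole; 10 vinylboronic acid pinacol ester; 11 3-methoxyphenyllithium; 12 the lithium vinylboron ate complex; 13 the benzylic pinacol boronate; 14 the tetramethyl ether of the target; 15 the target.

## Analysis of the target

Compound 15 (C28H26O5) is an open-chain bis(bibenzyl): four benzene rings joined by two CH2–CH2 bridges and one diaryl ether oxygen, with no other ring. Ring A is a 3-hydroxyphenyl group, ring B a para-phenylene, ring C a 1,2,4-trisubstituted ring and ring D a 2,5-dihydroxyphenyl (hydroquinone) group. On ring C the hydroxyl is para to the C–D bridge and the aryloxy group is ortho to that hydroxyl and meta to the bridge. There is no stereocentre, so the only stereochemical event in the route is a transient one that is erased. The sensitive parts are the four free phenols, above all the hydroquinone of ring D, which oxidises easily to the quinone in air or base; all four are therefore carried as methyl ethers until the last step. The difficulty is not any single bond but economy: four differently oxygenated arenes must be joined through three linkers with the correct regiochemistry on ring C, without a long linear sequence. The strategy rests on the A–B bridge, an ethane-1,2-diyl unit in which each carbon carries exactly one aryl group (ring A on one, ring B on the other). That is the pattern a vinyl group acquires when it is arylated once at each carbon.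

## Retrosynthetic reasoning

**15 to 14.** The four O–H bonds are traced back to O–CH3. Methyl ethers are the one protecting group that survives an aryllithium, palladium catalysis, fluoride at raised temperature and hydrogenation alike. They come off together in one Lewis-acid step that leaves the diaryl ether intact, so the air-sensitive hydroquinone appears only at the very end.

**14 to 13.** The benzylic C–H bond next to ring A is traced back to a C–B bond. The boron is the residue of the coupling that builds the bridge. It sits on a benzylic carbon, where a fluoride-activated boronate is protonated comparatively easily, so a single step removes it. The stereocentre that 13 carries vanishes with it.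

**13 to 12 and 8 (key disconnection).** Both aryl–carbon bonds of the A–B bridge are cut: ring A to the boron-bearing carbon and ring B to the neighbouring CH2. What remains between them is the two-carbon vinyl unit of 10. The cut is made here because:
- this bridge is the only place where two simple arene partners meet a C2 unit that is itself a stock reagent;
- it lets the large fragment 8 enter in the last C–C bond-forming step, giving maximum convergence;
- two skeletal bonds form in one operation.

Ring A is chosen as the migrating group, supplied as 11 from 9, because a cheap aryllithium can be used in slight excess. The valuable fragment 8 is then the limiting electrophile and never meets a free organolithium, since 11 is trapped by 10 as the ate complex 12 before 8 is added. The forward reaction has to make the aryl group shift from boron to carbon under palladium activation, rather than transfer directly to palladium.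

**8 to 6 and 7.** The diaryl ether is cut at the ring B–O bond. The oxygen then stays on ring C, where it already sits as a free phenol in 6. Ring B arrives as a boronic acid whose para bromine is untouched by copper at room temperature and becomes the handle for the key step. Cutting the ring C–O bond instead would require a halide on the electron-rich ring C and would offer no such orthogonal handle.

**6 to 5 to 3 and 4 (4 from 2, 2 from 1).** The C–D bridge is cut at its central C–C bond, written as a C=C bond in 5. Olefination of 3 with ylide 4, then hydrogenation, forms it. The geometry of 5 is irrelevant. Aldehyde 3 is chosen because its substitution is exactly that of ring C: the free hydroxyl meta to the formyl group becomes the ether oxygen, and the methoxy group para to it becomes the ring C hydroxyl. Because the hydroxyl of 3 is meta to the formyl group, its phenoxide does not deactivate the carbonyl by resonance, so no protecting group is spent on it. Ylide 4 comes from salt 2, made in one step from chloride 1.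

## Alternatives that were turned down

**Alternative 1: ring C by Robinson annulation.**
- Disconnection: ring C is opened across two C–C bonds to an aryloxyacetone A2 (already carrying rings A and B) and a 2-substituted acrolein A3 (carrying ring D).
- Forward key step: secondary-amine catalysis adds A2 through its oxygen-bearing carbon to A3, and aldol condensation of the methyl group closes the cyclohexenone A1.
- For it: the oxygen pattern of ring C is fixed by the bond construction itself; no organolithium, palladium or copper step is needed. On these points it is at least as strong as the chosen route.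
- Against it:
  - A1 is not aromatic and must still be dehydrogenated. From A1 a second aromatisation path is open, in which the aryloxy group at C6 is eliminated with the C5 hydrogen; this would cut the very ether the step was meant to install.
  - A3 is a polymerisation-prone acceptor that has to be made.
  - A2 presupposes that the A–B bibenzyl has already been assembled by some other C–C bond formation.
  - Two stereocentres are created only to be destroyed.
- Comparison: the chosen route takes the ring C pattern from 3 at no cost, so the one real advantage of this alternative is not needed, and it is several steps longer.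

**Alternative 2: ring A by [3+3] cyclocondensation.**
- Disconnection: ring A is opened to the bis(silyl enol ether) diene A5 and a β-keto acetal A6 that carries rings B, C and D.
- Forward key step: a strong oxophilic Lewis acid joins the terminal carbon of A5 to the acetal carbon and the central carbon to the ketone, giving the 6-substituted salicylate A4 after aromatisation.
- For it: ring A arrives with a free hydroxyl, so one ether fewer has to be cleaved, and the ring-forming step needs no cryogenic organometallic. On both points it is stronger than the chosen route.
- Against it:
  - The two bridge carbons are already attached to ring B in A6, so the A–B bridge bond to ring B still has to be made beforehand, and A6 is a multi-step linear construct.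
  - The ester of A4 must be hydrolysed and the salicylic acid decarboxylated under forcing conditions.
  - The orientation of the cyclocondensation (acetal against ketone) decides between the 6- and the 4-substituted salicylate.
- Comparison: it builds from scratch an arene that 9 supplies ready-made. The chosen route offers convergence instead: rings A and B are joined through the bridge in a single late operation.

**Alternative 3: ring B from a pyrone and an ynol ether.**
- Disconnection: ring B is opened to the 5-acyl-2-pyrone A8 (carrying ring A) and the aryl ethynyl ether A9 (carrying rings C and D).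
- Forward key step: inverse-demand [4+2] addition, with the nucleophilic terminal alkyne carbon bonding to the electrophilic C6 of A8, then decarboxylative cycloreversion, gives the benzyl aryl ketone A7 with the ether oxygen para to the acyl group.
- For it: the diaryl ether is never made by cross-coupling because the oxygen is built into ring B, and the regiochemistry follows from the polarisation of both partners. This is stronger than the copper-mediated arylation of the chosen route.
- Against it:
  - A9 is a sensitive ynol ether that needs its own multi-step preparation from the ring C phenol.
  - A8 has to be assembled from a pyrone acid derivative.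
  - The enolisable ketone of A7 must afterwards be reduced to CH2.
- Comparison: it constructs a para-disubstituted benzene that 7 delivers directly and costs at least three more steps. The chosen route accepts one moderate C–O coupling in exchange for commercial ring B and a shorter sequence.

Key step: step 5

## Route

Remark on the chemistry: 2,5-dimethoxybenzyl chloride (1) is taken as a stock chemical. The boron-bearing carbon of 13 is a stereocentre whose configuration is left open, because step 6 removes it.

**Step 1**
Reactants: 1 2,5-dimethoxybenzyl chloride
Product: 2 (2,5-dimethoxybenzyl)triphenylphosphonium chloride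
Conditions: PPh3, toluene, reflux; filter the salt
Reagents that add atoms: triphenylphosphine, c1ccc(cc1)P(c1ccccc1)c1ccccc1
Why: SN2 quaternisation of a benzylic chloride by a phosphine; the salt should precipitate from toluene and need no chromatography.

**Step 2**
Reactants: 2 (2,5-dimethoxybenzyl)triphenylphosphonium chloride; 3 isovanillin (3-hydroxy-4-methoxybenzaldehyde)
Product: 5 5-[2-(2,5-dimethoxyphenyl)ethenyl]-2-methoxyphenol (E/Z mixture), via phosphonium ylide 4 (not isolated)
Conditions: KOtBu (2.3 equiv), THF, 0 °C (ylide first), then 3, 0 °C → rt; aq. NH4Cl
Reagents that add atoms: none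
Why: Wittig olefination with a semi-stabilised benzylic ylide; the second equivalent of base turns 3 into its phenoxide, which lies meta to the formyl group and so does not deactivate it by resonance. The E/Z mixture is of no consequence because the alkene is hydrogenated next.

**Step 3**
Reactants: 5 5-[2-(2,5-dimethoxyphenyl)ethenyl]-2-methoxyphenol
Product: 6 5-[2-(2,5-dimethoxyphenyl)ethyl]-2-methoxyphenol
Conditions: H2 (1 atm), 10% Pd/C (palladium on carbon), EtOAc/EtOH, rt
Reagents that add atoms: none
Why: Heterogeneous catalytic hydrogenation of a stilbene; both isomers should converge on the bibenzyl, and no hydrogenolysable group is present.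

**Step 4**
Reactants: 6 5-[2-(2,5-dimethoxyphenyl)ethyl]-2-methoxyphenol; 7 4-bromophenylboronic acid
Product: 8 2-[2-[3-(4-bromophenoxy)-4-methoxyphenyl]ethyl]-1,4-dimethoxybenzene
Conditions: Cu(OAc)2 (2 equiv), pyridine, 4 Å MS, CH2Cl2, dry air, rt
Reagents that add atoms: none
Why: Chan–Evans–Lam O-arylation: the aryl group passes from boron to a divalent copper phenoxide, and after oxidation to trivalent copper the C–O bond forms by reductive elimination. Copper does not insert into the C–Br bond at room temperature, so the bromine survives as the handle for step 5.

**Step 5**
Reactants: 9 3-bromoanisole; 10 vinylboronic acid pinacol ester; 8 2-[2-[3-(4-bromophenoxy)-4-methoxyphenyl]ethyl]-1,4-dimethoxybenzene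
Product: 13 2-[1-(3-methoxyphenyl)-2-[4-[5-[2-(2,5-dimethoxyphenyl)ethyl]-2-methoxyphenoxy]phenyl]ethyl]-4,4,5,5-tetramethyl-1,3,2-dioxaborolane (configuration at the boron-bearing carbon not defined), via 3-methoxyphenyllithium 11 (not isolated), via lithium (3-methoxyphenyl)(vinyl)pinacolatoborate 12 (not isolated)
Conditions: 9 (1.2 equiv), t-BuLi (2.4 equiv), Et2O, −78 °C; 10 (1.2 equiv), −78 °C → rt; evaporate, THF; 8 (1.0 equiv), Pd(OAc)2 (2 mol%), 1,1′-bis[bis(4-methoxy-3,5-dimethylphenyl)phosphino]-2,2′-bis[(dimethylamino)(phenyl)methyl]ferrocene (MandyPhos type, one enantiomer, 2.4 mol%), NaOSO2CF3 (NaOTf, 3 equiv), 60 °C; non-oxidative aqueous work-up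
Reagents that add atoms: none
Why: Aryllithium 11, made by bromine–lithium exchange, adds to the empty orbital on boron of 10 and gives the four-coordinate ate complex 12. Oxidative addition of 8 to the zerovalent palladium bisphosphine complex gives an arylpalladium bromide, and NaOTf removes bromide as NaBr so that the cationic divalent palladium centre can bind the vinyl group of 12. This coordination triggers a 1,2-metallate shift: the 3-methoxyphenyl group moves from boron to the adjacent carbon anti to palladium while the terminal carbon bonds to palladium, and C(sp3)–C(sp2) reductive elimination then attaches ring B and returns zerovalent palladium. The closest known reaction type is the palladium-catalysed conjunctive cross-coupling of vinylboron ate complexes with aryl triflates and bromides, used here with an aryl migrating group and an electron-rich aryl bromide. No ring is closed. The one new stereocentre, the boron-bearing benzylic carbon, is set by the chiral ligand, but step 6 replaces boron by hydrogen, so neither its sense nor its purity matters. The selectivity needed is metallate shift over direct transfer of aryl or vinyl from boron to palladium and over β-hydride elimination of the alkylpalladium intermediate; the wide-bite-angle electron-rich bisphosphine and the halide-free cationic palladium should secure the first, and fast reductive elimination from the bisphosphine complex the second. The methyl ethers and the diaryl ether of 8 are inert to the borate, and all of 11 is consumed by 10 before 8 is added.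

**Step 6**
Reactants: 13 the benzylic pinacol boronate of step 5
Product: 14 1-[5-[2-(2,5-dimethoxyphenyl)ethyl]-2-methoxyphenoxy]-4-[2-(3-methoxyphenyl)ethyl]benzene
Conditions: Bu4NF·3H2O (3 equiv), toluene, 80 °C
Reagents that add atoms: none
Why: Fluoride-promoted protodeboronation of a benzylic boronic ester: fluoride adds to boron, and the benzylic C–B bond of the resulting boronate is protonated by the water of hydration, with the developing negative charge stabilised by the 3-methoxyphenyl ring. The stereocentre is lost, so the stereochemical course is immaterial.

**Step 7**
Reactants: 14 1-[5-[2-(2,5-dimethoxyphenyl)ethyl]-2-methoxyphenoxy]-4-[2-(3-methoxyphenyl)ethyl]benzene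
Product: 15 2-[2-[4-hydroxy-3-[4-[2-(3-hydroxyphenyl)ethyl]phenoxy]phenyl]ethyl]benzene-1,4-diol (target)
Conditions: BBr3 (8 equiv), CH2Cl2, −78 °C → rt, Ar; MeOH then H2O, 0 °C; wash with aq. Na2S2O4
Reagents that add atoms: none
Why: Lewis-acid cleavage of aryl methyl ethers: O–B coordination, then SN2 attack of bromide on the methyl group. The diaryl ether has no alkyl carbon to attack and should survive. Exclusion of air and the dithionite wash keep ring D in the hydroquinone state.

## Compound list

1 | 2,5-dimethoxybenzyl chloride [2-(chloromethyl)-1,4-dimethoxybenzene] | COc1ccc(OC)c(CCl)c1 | starting material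
2 | (2,5-dimethoxybenzyl)triphenylphosphonium chloride | COc1ccc(OC)c(C[P+](c2ccccc2)(c2ccccc2)c2ccccc2)c1.[Cl-] | intermediate
3 | isovanillin (3-hydroxy-4-methoxybenzaldehyde) | COc1ccc(C=O)cc1O | starting material
4 | (2,5-dimethoxybenzylidene)triphenylphosphorane (ylide, not isolated) | COc1ccc(OC)c(C=P(c2ccccc2)(c2ccccc2)c2ccccc2)c1 | intermediate
5 | 5-[2-(2,5-dimethoxyphenyl)ethenyl]-2-methoxyphenol (E/Z mixture) | COc1ccc(OC)c(C=Cc2ccc(OC)c(O)c2)c1 | intermediate
6 | 5-[2-(2,5-dimethoxyphenyl)ethyl]-2-methoxyphenol | COc1ccc(OC)c(CCc2ccc(OC)c(O)c2)c1 | intermediate
7 | 4-bromophenylboronic acid | OB(O)c1ccc(Br)cc1 | starting material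
8 | 2-[2-[3-(4-bromophenoxy)-4-methoxyphenyl]ethyl]-1,4-dimethoxybenzene | COc1ccc(OC)c(CCc2ccc(OC)c(Oc3ccc(Br)cc3)c2)c1 | intermediate
9 | 3-bromoanisole | COc1cccc(Br)c1 | starting material
10 | vinylboronic acid pinacol ester | C=CB1OC(C)(C)C(C)(C)O1 | starting material
11 | 3-methoxyphenyllithium (not isolated) | [Li]c1cccc(OC)c1 | intermediate
12 | lithium (3-methoxyphenyl)(vinyl)pinacolatoborate (not isolated) | [Li+].C=C[B-]1(c2cccc(OC)c2)OC(C)(C)C(C)(C)O1 | intermediate
13 | 2-[1-(3-methoxyphenyl)-2-[4-[5-[2-(2,5-dimethoxyphenyl)ethyl]-2-methoxyphenoxy]phenyl]ethyl]-4,4,5,5-tetramethyl-1,3,2-dioxaborolane (configuration at C–B not defined) | COc1cccc(C(Cc2ccc(Oc3cc(CCc4cc(OC)ccc4OC)ccc3OC)cc2)B2OC(C)(C)C(C)(C)O2)c1 | intermediate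
14 | 1-[5-[2-(2,5-dimethoxyphenyl)ethyl]-2-methoxyphenoxy]-4-[2-(3-methoxyphenyl)ethyl]benzene | COc1cccc(CCc2ccc(Oc3cc(CCc4cc(OC)ccc4OC)ccc3OC)cc2)c1 | intermediate
15 | 2-[2-[4-hydroxy-3-[4-[2-(3-hydroxyphenyl)ethyl]phenoxy]phenyl]ethyl]benzene-1,4-diol | Oc1cccc(CCc2ccc(Oc3cc(CCc4cc(O)ccc4O)ccc3O)cc2)c1 | target

## Step count and risks

Total steps: 7. Longest linear sequence: 7 steps (1 to 15); 9 and 10 enter convergently in step 5.

**Step 5 (key step).** The most likely failure is that the ate complex 12 transfers its aryl or vinyl group directly to palladium in a Suzuki-type transmetalation instead of undergoing the metallate shift. This is favoured if bromide from the lithiation or from 8 stays bound to palladium and blocks the site the alkene needs. Slow oxidative addition of the electron-rich bromide would add to the problem.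
Fallback: set out from 8 and run a Mizoroki–Heck reaction with commercial 3-vinylanisole (Pd(OAc)2, P(o-tol)3, Et3N, DMF, 100 °C). This should give 2-[2-[4-methoxy-3-[4-[(E)-2-(3-methoxyphenyl)ethenyl]phenoxy]phenyl]ethyl]-1,4-dimethoxybenzene F1. Hydrogenation of F1 (H2, Pd/C, EtOAc) returns to the route at 14, bypassing 13 and step 6.

**Step 6.** Protonolysis of the C–B bond may be too slow for a secondary benzylic ester, which stabilises the developing carbanion less than tertiary or diaryl systems do. Prolonged heating with fluoride could then let adventitious oxidation of the C–B bond compete.
Fallback: set out from 13 and oxidise the C–B bond (H2O2, NaOH, THF, 0 °C) to 1-(3-methoxyphenyl)-2-[4-[5-[2-(2,5-dimethoxyphenyl)ethyl]-2-methoxyphenoxy]phenyl]ethanol F2. Hydrogenolysis of the benzylic C–O bond of F2 (H2, Pd/C, AcOH, trace HClO4) returns to the route at 14.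

**Step 4.** The boronic acid may be used up by homocoupling and protodeboronation faster than it arylates the ortho-methoxy-substituted phenol, leaving the conversion incomplete.
Fallback: set out from 6 and use an Ullmann-type coupling with commercial 1-bromo-4-iodobenzene (CuI, N,N-dimethylglycine, Cs2CO3, dioxane, 90 °C). Monovalent copper inserts selectively into the C–I bond, and the path returns to the route at 8 directly. No new compound is made on it.

**Step 2.** The potassium phenoxide of 3 may precipitate, or proton transfer from the free phenol may quench part of the ylide, so that the olefination stalls.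
Fallback: change the order of events. Set out from 3 and arylate it first with 7 (Cu(OAc)2, pyridine, 4 Å MS, CH2Cl2, air) to give 3-(4-bromophenoxy)-4-methoxybenzaldehyde F3. Wittig reaction of F3 with ylide 4 gives 2-[2-[3-(4-bromophenoxy)-4-methoxyphenyl]ethenyl]-1,4-dimethoxybenzene F4 as an E/Z mixture. Diimide reduction of F4 (p-toluenesulfonyl hydrazide, NaOAc, aq. THF, reflux) leaves the C–Br bond alone and returns to the route at 8, bypassing 5 and 6.

## Further compounds

F1 | step 5 | 2-[2-[4-methoxy-3-[4-[(E)-2-(3-methoxyphenyl)ethenyl]phenoxy]phenyl]ethyl]-1,4-dimethoxybenzene | COc1cccc(/C=C/c2ccc(Oc3cc(CCc4cc(OC)ccc4OC)ccc3OC)cc2)c1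
F2 | step 6 | 1-(3-methoxyphenyl)-2-[4-[5-[2-(2,5-dimethoxyphenyl)ethyl]-2-methoxyphenoxy]phenyl]ethanol (configuration not defined) | COc1cccc(C(O)Cc2ccc(Oc3cc(CCc4cc(OC)ccc4OC)ccc3OC)cc2)c1
F0 | step 4 | none | none
F3 | step 2 | 3-(4-bromophenoxy)-4-methoxybenzaldehyde | COc1ccc(C=O)cc1Oc1ccc(Br)cc1
F4 | step 2 | 2-[2-[3-(4-bromophenoxy)-4-methoxyphenyl]ethenyl]-1,4-dimethoxybenzene (E/Z mixture) | COc1ccc(OC)c(C=Cc2ccc(OC)c(Oc3ccc(Br)cc3)c2)c1
A1 | alternative 1 | 4-[2-(2,5-dimethoxyphenyl)ethyl]-6-[4-[2-(3-methoxyphenyl)ethyl]phenoxy]cyclohex-2-en-1-one (mixture of diastereomers) | O=C1C=CC(CCc2cc(OC)ccc2OC)CC1Oc1ccc(CCc2cccc(OC)c2)cc1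
A2 | alternative 1 | 1-[4-[2-(3-methoxyphenyl)ethyl]phenoxy]propan-2-one | CC(=O)COc1ccc(CCc2cccc(OC)c2)cc1
A3 | alternative 1 | 4-(2,5-dimethoxyphenyl)-2-methylidenebutanal | C=C(CCc1cc(OC)ccc1OC)C=O
A4 | alternative 2 | methyl 2-hydroxy-6-[2-[4-[5-[2-(2,5-dimethoxyphenyl)ethyl]-2-methoxyphenoxy]phenyl]ethyl]benzoate | COC(=O)c1c(O)cccc1CCc1ccc(Oc2cc(CCc3cc(OC)ccc3OC)ccc2OC)cc1
A5 | alternative 2 | 1-methoxy-1,3-bis(trimethylsilyloxy)buta-1,3-diene | COC(O[Si](C)(C)C)=CC(=C)O[Si](C)(C)C
A6 | alternative 2 | 1,1-dimethoxy-5-[4-[5-[2-(2,5-dimethoxyphenyl)ethyl]-2-methoxyphenoxy]phenyl]pentan-3-one | COC(OC)CC(=O)CCc1ccc(Oc2cc(CCc3cc(OC)ccc3OC)ccc2OC)cc1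
A7 | alternative 3 | 1-[4-[5-[2-(2,5-dimethoxyphenyl)ethyl]-2-methoxyphenoxy]phenyl]-2-(3-methoxyphenyl)ethanone | COc1cccc(CC(=O)c2ccc(Oc3cc(CCc4cc(OC)ccc4OC)ccc3OC)cc2)c1
A8 | alternative 3 | 5-[2-(3-methoxyphenyl)acetyl]-2H-pyran-2-one | COc1cccc(CC(=O)c2ccc(=O)oc2)c1
A9 | alternative 3 | 4-[2-(2,5-dimethoxyphenyl)ethyl]-2-(ethynyloxy)-1-methoxybenzene | C#COc1cc(CCc2cc(OC)ccc2OC)ccc1OC
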